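## Retrosynthetic overview

1. The C10 angelate and C11 carbinol come from a 1,2 O→O angeloyl shift. The C10 carbinol comes from a C8-hydroxyl-directed anti reduction of a β-hydroxy ketone, so no protecting groups are needed.
2. The C8–C9 bond comes from a reagent-controlled boron aldol between a ring-complete α-substituted acrolein and an α-angeloyloxy methyl ketone. That ketone is made by C–O alkylation of angelate.
3. The enal comes from allylic oxidation of the isopropenyl methyl group. The C2 ester comes from acylation, the oxirane from C2-OH-directed epoxidation, and the C2 carbinol from Luche reduction.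
4. The key disconnection is the C1–OAc carbon–oxygen bond. It is made on (R)-carvone by a stereoinvertive λ3-iodane α'-acetoxylation. This contra-steric C–O bond is the stereochemical root from which C2, C3 and C4 are relayed.
5. Ring order: the carbocycle, with C6, is bought with (R)-carvone. The oxirane is the only ring formed (step 3).

Assumption: operations run in one flask, or on an unpurified crude after a solvent switch, count as one step.

Numbering (bisabolane): C1 = CH–OAc, C2 = CH–OAng, C3 = oxirane C(CH3), C4 = oxirane CH, C5 = CH2, C6 = CH bearing the side chain, C7(=C14H2), C8 = CH–OH, C9 = CH2, C10 = CH–OAng, C11 = C(OH)(CH3)2. Ang = (Z)-2-methylbut-2-enoyl.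

The target is (1R,2R,3S,4S,6S,8R,10R). The side chain, both ring ester oxygens and the oxirane oxygen lie on one face (β). The C8/C10 oxygens are anti.

## Route

Step 1
Reactants: 1 (R)-(−)-carvone
Product: 4 cis-6-acetoxycarvone = (1R,6S)-3-methyl-2-oxo-6-(prop-1-en-2-yl)cyclohex-3-en-1-yl acetate (OAc cis to isopropenyl), via TMS dienol ether 2 (not isolated), via trans-iodonium salt 3 (not isolated)
Conditions: LiN(i-Pr)2, THF, −78 °C, then TMSCl; evaporate, CH2Cl2; PhIO/HBF4·OEt2 (1:1, 1.05 equiv), −78 °C, 20 min; n-Bu4NOAc (3 equiv), −78 to −40 °C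
Reagents that add atoms: tetrabutylammonium acetate, CCCC[N+](CCCC)(CCCC)CCCC.CC(=O)[O-]
Why: Proposed new method: stereoinvertive α'-acetoxylation, in which the cationic λ3-iodane is attacked by the silyl dienol ether at carbon C1 (silicon blocks an oxygen–iodine bond) from the face anti to the isopropenyl group to give the trans carbon–iodine bond of 3, whose only β-hydrogen (H-6) is syn-clinal so that anti elimination to the phenol is geometrically disfavoured, and free acetate then displaces the hypernucleofuge iodobenzene by SN2 with inversion, so the new C1–O bond ends up cis to the side chain, the opposite of what enolate oxidation gives; the closest known reaction types are the formation of α-(phenyliodonio) ketone salts from silyl enol ethers with PhIO/HBF4 and the iodane-mediated α-acetoxylation or α-tosyloxylation of ketones, neither of which has been used for contra-steric diastereocontrol on a cross-conjugated dienol ether.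

Step 2
Reactants: 4 cis-6-acetoxycarvone
Product: 5 (1R,2S,6S)-2-hydroxy-3-methyl-6-(prop-1-en-2-yl)cyclohex-3-en-1-yl acetate (OH, OAc, isopropenyl all cis)
Conditions: NaBH4, CeCl3·7H2O, MeOH, −78 °C
Reagents that add atoms: none
Why: Luche 1,2-reduction, in which hydride adds to C2 anti to the axial C1 acetoxy group (polar Felkin–Anh, and the same α face that carvone itself prefers), setting the C2 carbinol cis to the acetate and the isopropenyl group, while the cold, weakly acidic medium suppresses 1,2-acetyl migration.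

Step 3
Reactants: 5 all-cis allylic alcohol
Product: 6 (1R,2R,3R,4S,6S)-2-hydroxy-1-methyl-4-(prop-1-en-2-yl)-7-oxabicyclo[4.1.0]heptan-3-yl acetate (oxirane cis to OH)
Conditions: VO(acac)2 (2 mol %), t-BuOOH (decane, 1.3 equiv), CH2Cl2, 0 °C to rt
Reagents that add atoms: tert-butyl hydroperoxide, CC(C)(C)OO
Why: Hydroxyl-directed vanadium-catalysed epoxidation (Sharpless–Michaelson type), in which the C2 alkoxide-bound peroxovanadium species delivers oxygen to its own face, setting C3 and C4 with the oxirane cis to O2, and leaves the non-allylic isopropenyl alkene untouched.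

Step 4
Reactants: 6 epoxy alcohol; 7 angelic acid
Product: 9 (1S,2R,3R,4S,6S)-3-acetoxy-1-methyl-4-(prop-1-en-2-yl)-7-oxabicyclo[4.1.0]heptan-2-yl (Z)-2-methylbut-2-enoate, via mixed anhydride 8 (not isolated)
Conditions: 7, 2,4,6-Cl3C6H2COCl, Et3N, PhMe, rt, 2 h; then 6, 75 °C, 36 h
Reagents that add atoms: none
Why: Yamaguchi-type mixed-anhydride esterification run without a nucleophilic catalyst, the established way to acylate hindered secondary alcohols with angelic acid without Z to E isomerisation, under conditions that create no stereocentre and are too weakly basic for fast acetyl migration or Payne rearrangement.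

Step 5
Reactants: 9 ring-complete isopropenyl compound
Product: 11 (1S,2R,3R,4S,6S)-3-acetoxy-1-methyl-4-(3-oxoprop-1-en-2-yl)-7-oxabicyclo[4.1.0]heptan-2-yl (Z)-2-methylbut-2-enoate (C8 enal), via allylic alcohol 10 (not isolated)
Conditions: SeO2 (0.5 equiv), t-BuOOH (3 equiv), CH2Cl2, rt; then MnO2 (15 equiv), rt
Reagents that add atoms: tert-butyl hydroperoxide, CC(C)(C)OO (terminal source of the new oxygen, passed on by SeO2, O=[Se]=O)
Why: Riley-type SeO2 allylic oxidation (ene reaction, then [2,3]-sigmatropic shift) at the only electron-rich alkene, which takes the methyl group because H-6 is tertiary, hindered and deactivated by the adjacent acetoxy group, followed by MnO2 oxidation of the primary allylic alcohol to the enal, with trisubstituted oxiranes and conjugated esters known to tolerate these conditions.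

Step 6
Reactants: 7 angelic acid; 12 3-bromo-3-methylbutan-2-one
Product: 14 2-methyl-3-oxobutan-2-yl (Z)-2-methylbut-2-enoate, via cesium angelate 13 (not isolated)
Conditions: Cs2CO3 (1.0 equiv), DMF, 0 °C to rt
Reagents that add atoms: none
Why: Carboxylate O-alkylation (substitution at a carbonyl-activated α-bromo ketone), which forms the C11–O bond with angelate acting as the nucleophile and never as an activated acyl donor, so the Z-alkene cannot isomerise and no stereocentre is involved.

Step 7
Reactants: 14 α-angeloyloxy methyl ketone; 11 enal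
Product: 17 (1R,2R,3S,4S,6S,8R)-1-acetoxy-2,11-diangeloyloxy-3,4-epoxy-8-hydroxybisabol-7(14)-en-10-one, via boron enolate 15 (not isolated), via boron aldolate 16 (not isolated)
Conditions: 14 (1.3 equiv), (−)-Ipc2BCl (1.2 equiv), Et3N, Et2O, 0 °C, 1 h; 11, −78 to −25 °C, 16 h; H2O2, pH 7 buffer, MeOH, 0 °C
Reagents that add atoms: none
Why: Paterson-type asymmetric boron aldol, in which 14 can enolise only at its methyl group, the boron enolate adds chemoselectively to the aldehyde through a cyclic transition state, and the (−)-Ipc ligands direct attack to the face giving (8R) (the mirror of the known (+)-Ipc2BCl outcome, (S)-allylic carbinols from methyl ketones and enals), while the excess of 14 leaves no B–Cl species to open the oxirane.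

Step 8
Reactants: 17 β-hydroxy ketone
Product: 19 target CNP0105552.1 = (1R,2R,3S,4S,6S,8R,10R)-1-acetoxy-2,10-diangeloyloxy-3,4-epoxybisabol-7(14)-ene-8,11-diol, via C11-angelate diol 18 (not isolated)
Conditions: Me4NBH(OAc)3 (6 equiv), MeCN/AcOH (2:1), −30 °C, 18 h; aq. NaHCO3, then Et3N (0.5 equiv), rt, same flask
Reagents that add atoms: none
Why: Evans–Saksena hydroxyl-directed reduction followed by 1,2 O→O acyl migration, in which the C8 alkoxy(diacetoxy)borohydride delivers hydride intramolecularly through a chair to set the anti (10R) carbinol of 18, whose secondary hydroxyl then takes the angeloyl group from the neighbouring tertiary oxygen through a five-membered orthoacid, driven by relief of strain in the tertiary ester, while the six-membered shift on to O8 is much slower.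

## Compound list

1 | (R)-(−)-carvone, (5R)-2-methyl-5-(prop-1-en-2-yl)cyclohex-2-en-1-one | C=C(C)[C@@H]1CC=C(C)C(=O)C1 | starting material
2 | {[(3R)-6-methyl-3-(prop-1-en-2-yl)cyclohexa-1,5-dien-1-yl]oxy}trimethylsilane (cross-conjugated TMS dienol ether of 1) | C=C(C)[C@@H]1CC=C(C)C(O[Si](C)(C)C)=C1 | intermediate
3 | [(1S,6S)-3-methyl-2-oxo-6-(prop-1-en-2-yl)cyclohex-3-en-1-yl](phenyl)iodonium tetrafluoroborate (iodine trans to isopropenyl) | C=C(C)[C@@H]1CC=C(C)C(=O)[C@H]1[I+]c2ccccc2.F[B-](F)(F)F | intermediate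
4 | cis-6-acetoxycarvone, (1R,6S)-3-methyl-2-oxo-6-(prop-1-en-2-yl)cyclohex-3-en-1-yl acetate | C=C(C)[C@@H]1CC=C(C)C(=O)[C@@H]1OC(C)=O | intermediate
5 | (1R,2S,6S)-2-hydroxy-3-methyl-6-(prop-1-en-2-yl)cyclohex-3-en-1-yl acetate (all-cis) | C=C(C)[C@@H]1CC=C(C)[C@H](O)[C@@H]1OC(C)=O | intermediate
6 | (1R,2R,3R,4S,6S)-2-hydroxy-1-methyl-4-(prop-1-en-2-yl)-7-oxabicyclo[4.1.0]heptan-3-yl acetate (all-cis) | C=C(C)[C@@H]1C[C@@H]2O[C@]2(C)[C@H](O)[C@@H]1OC(C)=O | intermediate
7 | angelic acid, (Z)-2-methylbut-2-enoic acid | C/C=C(/C)C(=O)O | starting material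
8 | angelic 2,4,6-trichlorobenzoic anhydride | C/C=C(/C)C(=O)OC(=O)c1c(Cl)cc(Cl)cc1Cl | intermediate
9 | (1S,2R,3R,4S,6S)-3-acetoxy-1-methyl-4-(prop-1-en-2-yl)-7-oxabicyclo[4.1.0]heptan-2-yl (Z)-2-methylbut-2-enoate | C=C(C)[C@@H]1C[C@@H]2O[C@]2(C)[C@H](OC(=O)/C(C)=C\C)[C@@H]1OC(C)=O | intermediate
10 | (1S,2R,3R,4S,6S)-3-acetoxy-4-(3-hydroxyprop-1-en-2-yl)-1-methyl-7-oxabicyclo[4.1.0]heptan-2-yl (Z)-2-methylbut-2-enoate | C=C(CO)[C@@H]1C[C@@H]2O[C@]2(C)[C@H](OC(=O)/C(C)=C\C)[C@@H]1OC(C)=O | intermediate
11 | (1S,2R,3R,4S,6S)-3-acetoxy-1-methyl-4-(3-oxoprop-1-en-2-yl)-7-oxabicyclo[4.1.0]heptan-2-yl (Z)-2-methylbut-2-enoate | C=C(C=O)[C@@H]1C[C@@H]2O[C@]2(C)[C@H](OC(=O)/C(C)=C\C)[C@@H]1OC(C)=O | intermediate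
12 | 3-bromo-3-methylbutan-2-one | CC(=O)C(C)(C)Br | starting material
13 | cesium (Z)-2-methylbut-2-enoate | C/C=C(/C)C(=O)[O-].[Cs+] | intermediate
14 | 2-methyl-3-oxobutan-2-yl (Z)-2-methylbut-2-enoate | CC(=O)C(C)(C)OC(=O)/C(C)=C\C | intermediate
15 | diisopinocampheylboron enolate of 14 (Ipc from (+)-α-pinene) | C=C(OB([C@@H]1C[C@@H]2C[C@H]([C@H]1C)C2(C)C)[C@@H]1C[C@@H]2C[C@H]([C@H]1C)C2(C)C)C(C)(C)OC(=O)/C(C)=C\C | intermediate
16 | O8-diisopinocampheylboron aldolate of 17 | C=C([C@H](OB([C@@H]3C[C@@H]4C[C@H]([C@H]3C)C4(C)C)[C@@H]3C[C@@H]4C[C@H]([C@H]3C)C4(C)C)CC(=O)C(C)(C)OC(=O)/C(C)=C\C)[C@@H]1C[C@@H]2O[C@]2(C)[C@H](OC(=O)/C(C)=C\C)[C@@H]1OC(C)=O | intermediate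
17 | (1R,2R,3S,4S,6S,8R)-1-acetoxy-2,11-diangeloyloxy-3,4-epoxy-8-hydroxybisabol-7(14)-en-10-one | C=C([C@H](O)CC(=O)C(C)(C)OC(=O)/C(C)=C\C)[C@@H]1C[C@@H]2O[C@]2(C)[C@H](OC(=O)/C(C)=C\C)[C@@H]1OC(C)=O | intermediate
18 | (1R,2R,3S,4S,6S,8R,10R)-1-acetoxy-2,11-diangeloyloxy-3,4-epoxybisabol-7(14)-ene-8,10-diol | C=C([C@H](O)C[C@@H](O)C(C)(C)OC(=O)/C(C)=C\C)[C@@H]1C[C@@H]2O[C@]2(C)[C@H](OC(=O)/C(C)=C\C)[C@@H]1OC(C)=O | intermediate
19 | CNP0105552.1, (1R,2R,3S,4S,6S,8R,10R)-1-acetoxy-2,10-diangeloyloxy-3,4-epoxybisabol-7(14)-ene-8,11-diol | C=C([C@H](O)C[C@@H](OC(=O)/C(C)=C\C)C(C)(C)O)[C@@H]1C[C@@H]2O[C@]2(C)[C@H](OC(=O)/C(C)=C\C)[C@@H]1OC(C)=O | target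

## Step count and risks

Total step count: 8. Longest linear sequence: 7 (steps 1, 2, 3, 4, 5, 7, 8, starting from 1).

Step 1 is the proposed new step and the most likely to fail. Possible failure modes:
- Acetate transfer from iodine with retention.
- Epimerisation of 3 through its ylide.
- Loss of PhI and a proton, giving the phenol.
- An oxygen-bound pathway that lets acetate enter anti to the isopropenyl group.

The fallback uses known chemistry and sets out from 1. The kinetic lithium enolate (LiN(i-Pr)2, THF, −78 °C) is hydroxylated with 2-(phenylsulfonyl)-3-phenyloxaziridine from the face anti to the isopropenyl group. This gives trans-6-hydroxycarvone F1. A Mitsunobu reaction (AcOH, PPh3, DIAD, PhMe, 0 °C) then inverts C1, and the route is rejoined at 4. The cost is one extra step.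

Step 7 may give only moderate reagent control, since methyl ketone boron enolates are the weakest case for Ipc ligands. The hindered, acid- and base-sensitive enal may also react sluggishly. The fallback sets out from 11 and replaces the aldol by alkynylation followed by hydration. 2-Methylbut-3-yn-2-ol is acylated with angelic anhydride under Bi(OTf)3 catalysis to give 2-methylbut-3-yn-2-yl angelate F2. Its zinc acetylide (Me2Zn, with the ProPhenol antipode that attacks the same aldehyde face as in step 7) adds to 11 to give propargylic alcohol F3. Hydration with Ph3PAuNTf2 in wet dioxane follows. The ester carbonyl attacks C10 in a 5-exo-dig mode, which places the ketone at C10, and the route is rejoined at 17.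

Step 8 may suffer in three ways:
- Slow reduction next to the quaternary carbon.
- Oxirane opening in AcOH.
- An acyl shift that either stalls at 18 or runs on to O8.

The fallback sets out from 17 and blocks O8, replacing substrate direction by reagent control.
- TESOTf/2,6-lutidine gives C8 triethylsilyl ether F4.
- (S)-Me-CBS oxazaborolidine with catecholborane (PhMe, −78 °C; the C(CH3)2OAng group acts as the large substituent) gives (10R)-carbinol F5.
- Et3N in CH2Cl2 moves the angeloyl group to the only free neighbouring hydroxyl, giving C10 angelate silyl ether F6.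
- HF·pyridine (THF, 0 °C) removes the silyl group, and the route is rejoined at 19.

## Further compounds

F1 | step 1 | trans-6-hydroxycarvone, (5S,6S)-6-hydroxy-2-methyl-5-(prop-1-en-2-yl)cyclohex-2-en-1-one | C=C(C)[C@@H]1CC=C(C)C(=O)[C@H]1O
F2 | step 7 | 2-methylbut-3-yn-2-yl (Z)-2-methylbut-2-enoate | C#CC(C)(C)OC(=O)/C(C)=C\C
F3 | step 7 | propargylic alcohol, 9,10-didehydro-10-deoxo analogue of 17 (same spatial arrangement at C8; 8S by CIP because the alkyne outranks C7) | C=C([C@H](O)C#CC(C)(C)OC(=O)/C(C)=C\C)[C@@H]1C[C@@H]2O[C@]2(C)[C@H](OC(=O)/C(C)=C\C)[C@@H]1OC(C)=O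
F4 | step 8 | O8-triethylsilyl ether of 17 | C=C([C@H](O[Si](CC)(CC)CC)CC(=O)C(C)(C)OC(=O)/C(C)=C\C)[C@@H]1C[C@@H]2O[C@]2(C)[C@H](OC(=O)/C(C)=C\C)[C@@H]1OC(C)=O
F5 | step 8 | O8-triethylsilyl ether of 18 | C=C([C@H](O[Si](CC)(CC)CC)C[C@@H](O)C(C)(C)OC(=O)/C(C)=C\C)[C@@H]1C[C@@H]2O[C@]2(C)[C@H](OC(=O)/C(C)=C\C)[C@@H]1OC(C)=O
F6 | step 8 | O8-triethylsilyl ether of 19 | C=C([C@H](O[Si](CC)(CC)CC)C[C@@H](OC(=O)/C(C)=C\C)C(C)(C)O)[C@@H]1C[C@@H]2O[C@]2(C)[C@H](OC(=O)/C(C)=C\C)[C@@H]1OC(C)=O
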